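## Retrosynthetic overview

1. Target 25 ⇒ dihydrobenzofuran 16 + pyrone 21 + a one-carbon unit (22), joined last by a Mannich/Michael methylene bridge.
2. Dihydrofuran ring of 16 (O1–C2–C3–C3a–C7a) ⇒ pyran ring of the (3S)-2,2-dimethylchroman-3-ol 12 by dehydrative 6→5 ring contraction. Enabling feature: the pyran oxygen O1 sits on the fully substituted gem-dimethyl carbon C2 next to the carbinol C3, so O1 can shift from C2 to C3 with inversion while the tertiary C2 leaves the ring and sheds a methyl proton to become the isopropenyl group.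
3. 12 ⇒ chromene 10 (asymmetric epoxidation of C3=C4, then benzylic C4–O hydrogenolysis) ⇒ para-O-(1,1-dimethylpropargyl) ether 6 of isobutyrylphloroglucinol (Claisen/oxa-6π cascade) ⇒ phloroglucinol 1.
4. Pyrone 21 ⇒ triketo ester 20 ⇒ methyl 3-oxopentanoate 17 + Weinreb amide 18.
5. Ring order: benzene ring bought; pyran (step 4); oxirane as a temporary ring (step 5, opened in step 6); furan by contraction of the pyran (step 7); pyranone separately (step 10).

Key step: step 7

Remark: the target stereocentre is R by CIP analysis of the SMILES. The (S,S)-salen catalyst is assumed to give the (3S,4S)-oxide, as is usual for 2,2-dimethylchromenes; the enantiomeric catalyst would be used if the opposite sense were found.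

## Route

Step 1
Reactants: 1 phloroglucinol; 2 isobutyryl chloride
Product: 3 2-methyl-1-(2,4,6-trihydroxyphenyl)propan-1-one
Conditions: AlCl3 (4 equiv), PhNO2/CH2Cl2, 0 °C to 40 °C; aq. HCl
Reagents that add atoms: none
Why: Friedel–Crafts C-acylation of the highly nucleophilic phloroglucinol should stop at the mono-ketone because the first acyl group, chelated to aluminium, deactivates the ring.

Step 2
Reactants: 3 2-methyl-1-(2,4,6-trihydroxyphenyl)propan-1-one; 4 3-chloro-3-methylbut-1-yne
Product: 5 1-{2,6-dihydroxy-4-[(2-methylbut-3-yn-2-yl)oxy]phenyl}-2-methylpropan-1-one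
Conditions: K2CO3 (1.2 equiv), KI, CuI (cat.), acetone, 50 °C
Reagents that add atoms: none
Why: Copper-assisted Williamson-type O-alkylation with the tertiary propargylic chloride is expected at the 4-OH only, since it is the most acidic hydroxyl and the only one not hydrogen-bonded to the ketone.

Step 3
Reactants: 5 1-{2,6-dihydroxy-4-[(2-methylbut-3-yn-2-yl)oxy]phenyl}-2-methylpropan-1-one
Product: 6 5-[(2-methylbut-3-yn-2-yl)oxy]-2-(2-methylpropanoyl)-1,3-phenylene diacetate
Conditions: Ac2O, pyridine, DMAP (cat.), CH2Cl2, 0 °C to rt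
Reagents that add atoms: acetic anhydride, CC(=O)OC(C)=O
Why: Standard O-acetylation masks both ortho hydroxyls, so that the propargylated oxygen is the only one able to close the pyran ring and the phenols are protected for the oxidation and triflation steps.

Step 4
Reactants: 6 5-[(2-methylbut-3-yn-2-yl)oxy]-2-(2-methylpropanoyl)-1,3-phenylene diacetate
Product: 10 2,2-dimethyl-6-(2-methylpropanoyl)-2H-chromene-5,7-diyl diacetate, via allenyl dienone 7 (not isolated), via allenylphenol 8 (not isolated), via o-quinone methide 9 (not isolated)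
Conditions: o-xylene, 140 °C
Reagents that add atoms: none
Why: Thermal aryl propargyl Claisen rearrangement to 7, enolisation to 8, 1,5-hydrogen shift to 9 and oxa-6π electrocyclisation form the 2,2-dimethyl-2H-chromene, and because the two ortho positions are equivalent and only one hydroxyl is free a single regioisomer is expected.

Step 5
Reactants: 10 2,2-dimethyl-6-(2-methylpropanoyl)-2H-chromene-5,7-diyl diacetate
Product: 11 (3S,4S)-3,4-epoxy-2,2-dimethyl-6-(2-methylpropanoyl)chromane-5,7-diyl diacetate
Conditions: (S,S)-Mn(salen)Cl (Jacobsen catalyst, 5 mol%), mCPBA, NMO, CH2Cl2, −78 °C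
Reagents that add atoms: mCPBA, O=C(OO)c1cccc(Cl)c1
Why: Jacobsen asymmetric epoxidation, for which cis-configured 2,2-dimethylchromenes are the best substrate class, should set C3 and C4 by catalyst control, and the anhydrous low-temperature protocol spares the aryl acetates.

Step 6
Reactants: 11 (3S,4S)-3,4-epoxy-2,2-dimethyl-6-(2-methylpropanoyl)chromane-5,7-diyl diacetate
Product: 12 (3S)-3-hydroxy-2,2-dimethyl-6-(2-methylpropanoyl)chromane-5,7-diyl diacetate
Conditions: H2 (1 atm), 10% Pd/C, EtOAc, rt
Reagents that add atoms: none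
Why: Catalytic hydrogenolysis should cleave only the benzylic C4–O bond of the aryl oxirane, so the C3–O bond keeps its S configuration and the hindered aryl ketone and the acetates are expected to survive.

Step 7
Reactants: 12 (3S)-3-hydroxy-2,2-dimethyl-6-(2-methylpropanoyl)chromane-5,7-diyl diacetate
Product: 15 (2R)-5-(2-methylpropanoyl)-2-(prop-1-en-2-yl)-2,3-dihydro-1-benzofuran-4,6-diyl diacetate, via C3 triflate 13 (not isolated), via oxiranium triflate 14 (not isolated)
Conditions: Tf2O (1.2 equiv), 2,6-lutidine (3 equiv), CH2Cl2, −78 °C to 0 °C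
Reagents that add atoms: none
Why: Triflation gives 13, in which the ring bond O1–C2 is antiperiplanar to the pseudo-equatorial C3–OTf bond, so O1 displaces triflate from the rear to give the bridged oxiranium ion 14, whose O1–C2 bond then breaks toward the tertiary, gem-dimethyl-stabilised C2 while 2,6-lutidine removes a methyl proton, turning C2 into the exocyclic isopropenyl carbon and the pyran into the dihydrofuran. The closest known reaction type is the dehydrative ring contraction of 2,2-dimethylchroman-3-ols and their sulfonates to 2-isopropenyl-2,3-dihydrobenzofurans by 1,2-aryloxy shift. The five-membered ring is closed by intramolecular backside substitution at C3 (3-exo-tet bridging followed by cleavage of the old O1–C2 bond, a net 1,2-oxygen shift). The only stereocentre is the former C3, which undergoes one stereospecific inversion, so substrate control turns (3S) into (2R). The step needs oxygen participation to beat methyl migration and elimination toward C4, which the antiperiplanar O1–C2 bond and the weak hindered base should secure, and it needs proton loss from a methyl group and not from the ring methine, which the six methyl hydrogens able to align with the breaking O1–C2 bond should secure. The acetates keep the phenols from being triflated, and the twisted, non-chelated ketone leaves O1 nucleophilic enough to participate.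

Step 8
Reactants: 15 (2R)-5-(2-methylpropanoyl)-2-(prop-1-en-2-yl)-2,3-dihydro-1-benzofuran-4,6-diyl diacetate
Product: 16 1-[(2R)-4,6-dihydroxy-2-(prop-1-en-2-yl)-2,3-dihydro-1-benzofuran-5-yl]-2-methylpropan-1-one
Conditions: NH3 (7 M in MeOH), 0 °C; then pH 5 buffer
Reagents that add atoms: none
Why: Ammonolysis of the two aryl acetates is fast at 0 °C and should touch neither the allylic aryl ether, nor the stereocentre, nor the hindered ketone.

Step 9
Reactants: 17 methyl 3-oxopentanoate; 18 N-methoxy-N-methylpropanamide
Product: 20 methyl 4-methyl-3,5-dioxoheptanoate, via dilithium dianion 19 (not isolated)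
Conditions: LDA (3 equiv), THF, −78 °C to 0 °C; then 18, −78 °C to rt; aq. HCl
Reagents that add atoms: none
Why: γ-Acylation of the β-keto ester dianion with a Weinreb amide, whose chelated tetrahedral adduct prevents over-addition, gives the 3,5-diketo ester, and its C4 stereocentre is of no consequence because it is lost on enolisation in the next step.

Step 10
Reactants: 20 methyl 4-methyl-3,5-dioxoheptanoate
Product: 21 6-ethyl-4-hydroxy-5-methyl-2H-pyran-2-one
Conditions: DBU (1.2 equiv), toluene, reflux; then aq. HCl
Reagents that add atoms: none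
Why: Base-mediated lactonisation of the C5 enol oxygen onto the ester with loss of methanol, followed by enolisation, gives the 4-hydroxy-2-pyrone.

Step 11
Reactants: 21 6-ethyl-4-hydroxy-5-methyl-2H-pyran-2-one; 22 N,N-dimethylmethyleneiminium iodide (Eschenmoser's salt); 16 1-[(2R)-4,6-dihydroxy-2-(prop-1-en-2-yl)-2,3-dihydro-1-benzofuran-5-yl]-2-methylpropan-1-one
Product: 25 3-{[(2R)-4,6-dihydroxy-5-(2-methylpropanoyl)-2-(prop-1-en-2-yl)-2,3-dihydro-1-benzofuran-7-yl]methyl}-6-ethyl-4-hydroxy-5-methyl-2H-pyran-2-one, via Mannich base hydroiodide 23 (not isolated), via methylidenepyrandione 24 (not isolated)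
Conditions: 21 + 22, MeCN, rt; then 16, 60 °C
Reagents that add atoms: none
Why: Mannich reaction at the only nucleophilic carbon (C3) of the pyrone gives 23, which on warming loses dimethylamine to the heterodiene 24, and this is trapped in a Michael-type Friedel–Crafts alkylation by the only free, strongly activated ring carbon (C7) of 16 without touching the stereocentre.

## Compound list

1 | phloroglucinol | Oc1cc(O)cc(O)c1 | starting material
2 | isobutyryl chloride | CC(C)C(Cl)=O | starting material
3 | 2-methyl-1-(2,4,6-trihydroxyphenyl)propan-1-one | CC(C)C(=O)c1c(O)cc(O)cc1O | intermediate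
4 | 3-chloro-3-methylbut-1-yne | CC(C)(Cl)C#C | starting material
5 | 1-{2,6-dihydroxy-4-[(2-methylbut-3-yn-2-yl)oxy]phenyl}-2-methylpropan-1-one | CC(C)C(=O)c1c(O)cc(OC(C)(C)C#C)cc1O | intermediate
6 | 5-[(2-methylbut-3-yn-2-yl)oxy]-2-(2-methylpropanoyl)-1,3-phenylene diacetate | CC(C)C(=O)c1c(OC(C)=O)cc(OC(C)(C)C#C)cc1OC(C)=O | intermediate
7 | 6-(3-methylbuta-1,2-dienyl)cyclohexa-2,4-dienone from the Claisen rearrangement of 6 (racemic, not isolated) | CC(C)C(=O)C1=C(OC(C)=O)C(C=C=C(C)C)C(=O)C=C1OC(C)=O | intermediate
8 | 5-hydroxy-4-(3-methylbuta-1,2-dien-1-yl)-2-(2-methylpropanoyl)-1,3-phenylene diacetate (not isolated) | CC(C)C(=O)c1c(OC(C)=O)cc(O)c(C=C=C(C)C)c1OC(C)=O | intermediate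
9 | o-quinone methide bearing the 3-methylbut-2-enylidene group (not isolated) | O=C1C=C(OC(C)=O)C(C(=O)C(C)C)=C(OC(C)=O)C1=CC=C(C)C | intermediate
10 | 2,2-dimethyl-6-(2-methylpropanoyl)-2H-chromene-5,7-diyl diacetate | CC(C)C(=O)c1c(OC(C)=O)cc2OC(C)(C)C=Cc2c1OC(C)=O | intermediate
11 | (3S,4S)-3,4-epoxy-2,2-dimethyl-6-(2-methylpropanoyl)chromane-5,7-diyl diacetate | CC(C)C(=O)c1c(OC(C)=O)cc2OC(C)(C)[C@H]3O[C@H]3c2c1OC(C)=O | intermediate
12 | (3S)-3-hydroxy-2,2-dimethyl-6-(2-methylpropanoyl)chromane-5,7-diyl diacetate | CC(C)C(=O)c1c(OC(C)=O)cc2OC(C)(C)[C@@H](O)Cc2c1OC(C)=O | intermediate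
13 | (3S)-2,2-dimethyl-6-(2-methylpropanoyl)-3-(trifluoromethanesulfonyloxy)chromane-5,7-diyl diacetate (not isolated) | CC(C)C(=O)c1c(OC(C)=O)cc2OC(C)(C)[C@@H](OS(=O)(=O)C(F)(F)F)Cc2c1OC(C)=O | intermediate
14 | bridged oxiranium triflate, O1 bonded to C8a, C2 and C3 (not isolated) | CC1(C)[C@H]2Cc3c(OC(C)=O)c(C(=O)C(C)C)c(OC(C)=O)cc3[O+]12.[O-]S(=O)(=O)C(F)(F)F | intermediate
15 | (2R)-5-(2-methylpropanoyl)-2-(prop-1-en-2-yl)-2,3-dihydro-1-benzofuran-4,6-diyl diacetate | C=C(C)[C@H]1Cc2c(OC(C)=O)c(C(=O)C(C)C)c(OC(C)=O)cc2O1 | intermediate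
16 | 1-[(2R)-4,6-dihydroxy-2-(prop-1-en-2-yl)-2,3-dihydro-1-benzofuran-5-yl]-2-methylpropan-1-one | C=C(C)[C@H]1Cc2c(O)c(C(=O)C(C)C)c(O)cc2O1 | intermediate
17 | methyl 3-oxopentanoate | CCC(=O)CC(=O)OC | starting material
18 | N-methoxy-N-methylpropanamide | CCC(=O)N(C)OC | starting material
19 | dilithium dianion (bis-enolate) of methyl 3-oxopentanoate (not isolated) | [Li+].[Li+].CC=C([O-])C=C([O-])OC | intermediate
20 | methyl 4-methyl-3,5-dioxoheptanoate | CCC(=O)C(C)C(=O)CC(=O)OC | intermediate
21 | 6-ethyl-4-hydroxy-5-methyl-2H-pyran-2-one | CCc1oc(=O)cc(O)c1C | intermediate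
22 | N,N-dimethylmethyleneiminium iodide (Eschenmoser's salt) | C=[N+](C)C.[I-] | starting material
23 | 3-[(dimethylamino)methyl]-6-ethyl-4-hydroxy-5-methyl-2H-pyran-2-one hydroiodide (not isolated) | CCc1oc(=O)c(C[NH+](C)C)c(O)c1C.[I-] | intermediate
24 | 6-ethyl-5-methyl-3-methylidene-2H-pyran-2,4(3H)-dione (not isolated) | CCC1=C(C)C(=O)C(=C)C(=O)O1 | intermediate
25 | 3-{[(2R)-4,6-dihydroxy-5-(2-methylpropanoyl)-2-(prop-1-en-2-yl)-2,3-dihydro-1-benzofuran-7-yl]methyl}-6-ethyl-4-hydroxy-5-methyl-2H-pyran-2-one | C=C(C)[C@H]1Cc2c(O)c(C(=O)C(C)C)c(O)c(Cc3c(O)c(C)c(CC)oc3=O)c2O1 | target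

## Step count and risks

Total step count: 11. Longest linear sequence: 9 steps (steps 1 to 8, then step 11); the pyrone branch has 2 steps (9 and 10).

Steps most likely to fail:

1. Step 7 (ring contraction). What may go wrong: methyl migration or elimination toward C4 from the conformer with a pseudo-axial triflate; loss of the ring methine proton instead of a methyl proton, which would end in an achiral benzofuran; capture of the tertiary cation by triflate. Fallback, from 6 back to 15, without a ring contraction: semi-hydrogenation of the alkyne of 6 (H2, Lindlar catalyst, quinoline, EtOAc) would give the 1,1-dimethylallyl ether F1. Aromatic Claisen rearrangement (toluene, 110 °C) would give the ortho-prenylphenol F2, in which only the para oxygen is free. Shi asymmetric epoxidation (the ketone enantiomer that gives the S oxirane, by the usual model the L-fructose-derived one; Oxone, NaHCO3 buffer at pH 7–8 to spare the acetates, MeCN/DMM/H2O, 0 °C) would give the epoxide F3. The neighbouring phenoxide would open it 5-exo-tet with inversion (Et3N, CH2Cl2) to the (R)-configured tertiary alcohol F4. Dehydration of F4 with the Burgess reagent (toluene, 50 °C) would give 15.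

2. Step 11 (methylene bridge). What may go wrong: self-coupling of the pyrone with its own Mannich base, hetero-Diels–Alder capture of the methylidenepyrandione by the isopropenyl group, and O- instead of C-attack. Fallback, from 16 back to 25, with the roles of the partners reversed: aminomethylation of 16 at its only free ring carbon with Eschenmoser's salt (CH2Cl2, rt) would give the phenolic Mannich base F5. Heating F5 with pyrone 21 (dioxane, 90 °C) would generate the ortho-quinone methide of the acylphloroglucinol, which C3 of the pyrone would trap to give 25.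

3. Step 5 (asymmetric epoxidation). What may go wrong: incomplete facial discrimination on this electron-poor chromene with an acetoxy group peri to C4, and acid-induced opening or rearrangement of the benzylic epoxide during reaction or isolation. Fallback, from 10 back to 12, which sets C3 by reduction and also bypasses step 6: racemic epoxidation of 10 (mCPBA, NaHCO3, CH2Cl2) would give the racemic epoxide F6. Meinwald rearrangement (ZnBr2 cat., CH2Cl2, −20 °C; hydride shift from C3 to the benzylic C4 cation) would give the chroman-3-one F7. Corey–Bakshi–Shibata reduction ((R)-Me-CBS, the enantiomer predicted when the quaternary C2 is the large group; catecholborane, toluene, −40 °C) would give 12.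

## Further compounds

F1 | step 7 | 5-[(2-methylbut-3-en-2-yl)oxy]-2-(2-methylpropanoyl)-1,3-phenylene diacetate | CC(C)C(=O)c1c(OC(C)=O)cc(OC(C)(C)C=C)cc1OC(C)=O
F2 | step 7 | 5-hydroxy-4-(3-methylbut-2-en-1-yl)-2-(2-methylpropanoyl)-1,3-phenylene diacetate | CC(C)C(=O)c1c(OC(C)=O)cc(O)c(CC=C(C)C)c1OC(C)=O
F3 | step 7 | 4-{[(2S)-3,3-dimethyloxiran-2-yl]methyl}-5-hydroxy-2-(2-methylpropanoyl)-1,3-phenylene diacetate | CC(C)C(=O)c1c(OC(C)=O)cc(O)c(C[C@@H]2OC2(C)C)c1OC(C)=O
F4 | step 7 | (2R)-2-(2-hydroxypropan-2-yl)-5-(2-methylpropanoyl)-2,3-dihydro-1-benzofuran-4,6-diyl diacetate | CC(C)(O)[C@H]1Cc2c(OC(C)=O)c(C(=O)C(C)C)c(OC(C)=O)cc2O1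
F5 | step 11 | 1-[(2R)-7-[(dimethylamino)methyl]-4,6-dihydroxy-2-(prop-1-en-2-yl)-2,3-dihydro-1-benzofuran-5-yl]-2-methylpropan-1-one | C=C(C)[C@H]1Cc2c(O)c(C(=O)C(C)C)c(O)c(CN(C)C)c2O1
F6 | step 5 | racemic 3,4-epoxy-2,2-dimethyl-6-(2-methylpropanoyl)chromane-5,7-diyl diacetate | CC(C)C(=O)c1c(OC(C)=O)cc2OC(C)(C)C3OC3c2c1OC(C)=O
F7 | step 5 | 2,2-dimethyl-6-(2-methylpropanoyl)-3-oxochromane-5,7-diyl diacetate | CC(C)C(=O)c1c(OC(C)=O)cc2OC(C)(C)C(=O)Cc2c1OC(C)=O
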